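**Plan**

- Retrosynthesis cuts, in order: the ester C(=O)–O bond at C9 (p-coumaric acid off); the C9 oxygen, traced back to a vinyl group on C3; the oxolane C2–C3 bond together with O1–C2, giving silyl-protected vanillin and an open-chain (Z)-allylsilane silyl ether; then the C3=C9 alkene (Wittig) and the C4–C5 bond (α-hydroxymethylation of an arylpropanal).
- Enabling feature: C2 of the oxolane lies between the ring oxygen O1 and an electron-rich 4-oxy-3-methoxyphenyl ring, so it can be an aryl-stabilised oxocarbenium carbon. C3 carries a one-carbon branch (C9), so C3=C9 can be the alkene of a (Z)-allylsilane with C3 as its γ-carbon.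
- Forward: the chain C5–C4(–C7')–C3=C9 is built first. The oxolane, the only ring made in the route, arises in one operation when the aldehyde and the allylsilane are joined. C9 is then trimmed to CH2OH and esterified.
- Stereochemistry: C4 comes from catalyst control (enamine catalysis). C3 and C2 come from C4 in the ring closure: allylic 1,3-strain of the (Z)-alkene gives 3,4-trans, and the (E)-oxocarbenium ion gives 2,3-cis.

Key step: step 8

Remark: the target is taken as drawn, (2S,3S,4R) at the oxolane, with the 2-aryl and 3-CH2O groups cis and the 3-CH2O and 4-arylmethyl groups trans. Numbering used: O1, C2 (aryl), C3 (branch C9), C4 (arylmethyl, C7'), C5. Ar = 3-methoxy-4-(triisopropylsilyloxy)phenyl.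

Step 1
Reactants: 1 methyl 3-(4-hydroxy-3-methoxyphenyl)propanoate
Product: 2 methyl 3-Ar-propanoate
Conditions: i-Pr3SiCl, imidazole, DMF, rt
Reagents that add atoms: chlorotriisopropylsilane CC(C)[Si](Cl)(C(C)C)C(C)C
Why: Imidazole-mediated O-silylation of the phenol; the aryl silyl ether should tolerate the hydride, ylide and Lewis-acid steps that follow and is removable at the end without touching an ester.

Step 2
Reactants: 2 methyl 3-Ar-propanoate
Product: 3 3-Ar-propanal
Conditions: i-Bu2AlH (1.05 equiv), CH2Cl2, −78 °C; aq. potassium sodium tartrate (KNaC4H4O6)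
Reagents that add atoms: none
Why: Partial reduction of a methyl ester, in which the tetrahedral aluminium hemiacetal is stable at −78 °C and releases the aldehyde only on work-up.

Step 3
Reactants: 3 3-Ar-propanal
Product: 4 (2S)-3-hydroxy-2-(Ar-methyl)propanal
Conditions: 37% aq. CH2O, (R)-2-[diphenyl(trimethylsilyloxy)methyl]pyrrolidine (0.2 equiv), pH 7 NaH2PO4/Na2HPO4 buffer, toluene, rt; used crude
Reagents that add atoms: formaldehyde C=O
Why: Organocatalytic α-hydroxymethylation (enamine cross-aldol); the CPh2OSiMe3 group shields one face of the (E)-enamine, so formaldehyde should add to the open face and set C4 as the (S)-aldehyde.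

Step 4
Reactants: 4 (2S)-3-hydroxy-2-(Ar-methyl)propanal
Product: 5 (2S)-2-(Ar-methyl)-3-(triethylsilyloxy)propanal
Conditions: Et3SiCl, imidazole, CH2Cl2, 0 °C
Reagents that add atoms: chlorotriethylsilane CC[Si](Cl)(CC)CC
Why: O-silylation of the primary alcohol, which blocks retro-aldol and hemiacetal formation and installs the silyl ether that later delivers O1.

Step 5
Reactants: 6 methyltriphenylphosphonium bromide; 7 (iodomethyl)trimethylsilane
Product: 9 triphenyl[2-(trimethylsilyl)ethyl]phosphonium iodide, via methylenetriphenylphosphorane 8 (not isolated)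
Conditions: n-BuLi, THF, 0 °C; then 7, 0 °C → rt; salt filtered off
Reagents that add atoms: none
Why: C-alkylation of a phosphorus ylide by a primary iodide, a standard way to make β-silylethyl phosphonium salts.

Step 6
Reactants: 9 triphenyl[2-(trimethylsilyl)ethyl]phosphonium iodide; 5 (2S)-2-(Ar-methyl)-3-(triethylsilyloxy)propanal
Product: 11 triethyl{[(2R,3Z)-2-(Ar-methyl)-5-(trimethylsilyl)pent-3-en-1-yl]oxy}silane, via silyl ylide 10 (not isolated)
Conditions: KN(SiMe3)2, THF, −78 → 0 °C; then 5, −78 °C → rt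
Reagents that add atoms: none
Why: Wittig olefination with a non-stabilised ylide under lithium-free conditions should give the (Z)-alkene through kinetic oxaphosphetane formation; no new stereocenter is formed and the low temperature should keep the α-center of 5 intact.

Step 7
Reactants: 12 vanillin
Product: 13 3-methoxy-4-(triisopropylsilyloxy)benzaldehyde
Conditions: i-Pr3SiCl, imidazole, DMF, rt
Reagents that add atoms: chlorotriisopropylsilane CC(C)[Si](Cl)(C(C)C)C(C)C
Why: Imidazole-mediated O-silylation of the phenol.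

Step 8
Reactants: 11 triethyl{[(2R,3Z)-2-(Ar-methyl)-5-(trimethylsilyl)pent-3-en-1-yl]oxy}silane; 13 3-methoxy-4-(triisopropylsilyloxy)benzaldehyde
Product: 15 (2S,3R,4R)-3-ethenyl-2-Ar-4-(Ar-methyl)oxolane, via oxocarbenium ion 14 (not isolated)
Conditions: Me3SiOTf (0.3 equiv), 2,6-di-tert-butyl-4-methylpyridine (0.1 equiv), CH2Cl2, −78 °C; Et3N quench at −78 °C
Reagents that add atoms: none
Why: Me3SiOTf converts aldehyde 13 and the Et3Si ether of 11 into a mixed silyl acetal and then into the aryl-stabilised (E)-oxocarbenium ion 14, whose C2 is attacked intramolecularly by the allylsilane γ-carbon (C3) in an anti-SE2' fashion, after which the β-silyl cation at C9 loses Me3Si+ to leave the vinyl group. The closest known reaction type is the intramolecular silyl-modified Sakurai (Prins-type) condensation of aldehydes with 5-silylpent-3-en-1-ol derivatives to 2-substituted 3-vinyloxolanes. The oxolane is closed by the C2–C3 bond in a five-membered closure that is endo with respect to the C2=O1+ bond and exo with respect to the C3=C9 bond. C3 is controlled by C4: allylic 1,3-strain in the (Z)-alkene holds H4 in the alkene plane, the tether through C5 brings C2 to one face and the arylmethyl group lies on the other, so the vinyl group should end trans to the arylmethyl group. C2 is controlled by the (E)-geometry of 14 (aryl anti to C5), which in the compact transition state puts the aryl group on the same side as C9 and should give the 2,3-cis product under kinetic control. The step needs attack through C3 and not C9 (secured by the β-silicon effect), a (Z)-alkene (secured in step 6) and no ionisation of the product at C2 (secured by −78 °C, substoichiometric Me3SiOTf, the hindered pyridine and the cold amine quench).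

Step 9
Reactants: 15 (2S,3R,4R)-3-ethenyl-2-Ar-4-(Ar-methyl)oxolane
Product: 17 [(2S,3S,4R)-2-Ar-4-(Ar-methyl)oxolan-3-yl]methanol, via aldehyde 16 (not isolated)
Conditions: O3, CH2Cl2/MeOH 4:1, −78 °C; then NaBH4, −78 → 0 °C
Reagents that add atoms: ozone [O-][O+]=O
Why: Reductive ozonolysis of the monosubstituted alkene; reduction in the same flask should spare the epimerisable cis-aldehyde 16 from base and chromatography, so no stereocenter is touched.

Step 10
Reactants: 17 [(2S,3S,4R)-2-Ar-4-(Ar-methyl)oxolan-3-yl]methanol; 18 p-coumaric acid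
Product: 19 [(2S,3S,4R)-2-Ar-4-(Ar-methyl)oxolan-3-yl]methyl (2E)-3-(4-hydroxyphenyl)prop-2-enoate
Conditions: PPh3, diisopropyl azodicarboxylate, THF, 0 °C → rt
Reagents that add atoms: none
Why: Mitsunobu esterification, in which the carboxylic acid is far more acidic than the phenol and acts as the pronucleophile, so the phenolic acid can be used unprotected; the carbinol carbon is CH2, so no stereocenter is involved.

Step 11
Reactants: 19 [(2S,3S,4R)-2-Ar-4-(Ar-methyl)oxolan-3-yl]methyl (2E)-3-(4-hydroxyphenyl)prop-2-enoate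
Product: 20 CNP0119373.2 (target)
Conditions: Bu4NF, AcOH (each 2.5 equiv), THF, 0 °C
Reagents that add atoms: none
Why: Fluoride cleavage of the two aryl silyl ethers, buffered with AcOH so that the cinnamate ester, the (E)-alkene and the benzylic C2–O1 bond should be left alone.

**Compound list**

1 | methyl 3-(4-hydroxy-3-methoxyphenyl)propanoate | COC(=O)CCc1ccc(O)c(OC)c1 | starting material
2 | methyl 3-[3-methoxy-4-(triisopropylsilyloxy)phenyl]propanoate | COC(=O)CCc1ccc(O[Si](C(C)C)(C(C)C)C(C)C)c(OC)c1 | intermediate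
3 | 3-[3-methoxy-4-(triisopropylsilyloxy)phenyl]propanal | O=CCCc1ccc(O[Si](C(C)C)(C(C)C)C(C)C)c(OC)c1 | intermediate
4 | (2S)-3-hydroxy-2-{[3-methoxy-4-(triisopropylsilyloxy)phenyl]methyl}propanal | COc1cc(C[C@H](C=O)CO)ccc1O[Si](C(C)C)(C(C)C)C(C)C | intermediate
5 | (2S)-2-{[3-methoxy-4-(triisopropylsilyloxy)phenyl]methyl}-3-(triethylsilyloxy)propanal | COc1cc(C[C@H](C=O)CO[Si](CC)(CC)CC)ccc1O[Si](C(C)C)(C(C)C)C(C)C | intermediate
6 | methyltriphenylphosphonium bromide | C[P+](c1ccccc1)(c1ccccc1)c1ccccc1.[Br-] | starting material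
7 | (iodomethyl)trimethylsilane | C[Si](C)(C)CI | starting material
8 | methylenetriphenylphosphorane | C=P(c1ccccc1)(c1ccccc1)c1ccccc1 | intermediate
9 | triphenyl[2-(trimethylsilyl)ethyl]phosphonium iodide | C[Si](C)(C)CC[P+](c1ccccc1)(c1ccccc1)c1ccccc1.[I-] | intermediate
10 | triphenyl[2-(trimethylsilyl)ethylidene]phosphorane | C[Si](C)(C)CC=P(c1ccccc1)(c1ccccc1)c1ccccc1 | intermediate
11 | triethyl{[(2R,3Z)-2-{[3-methoxy-4-(triisopropylsilyloxy)phenyl]methyl}-5-(trimethylsilyl)pent-3-en-1-yl]oxy}silane | COc1cc(C[C@H](/C=C\C[Si](C)(C)C)CO[Si](CC)(CC)CC)ccc1O[Si](C(C)C)(C(C)C)C(C)C | intermediate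
12 | vanillin (4-hydroxy-3-methoxybenzaldehyde) | COc1cc(C=O)ccc1O | starting material
13 | 3-methoxy-4-(triisopropylsilyloxy)benzaldehyde | COc1cc(C=O)ccc1O[Si](C(C)C)(C(C)C)C(C)C | intermediate
14 | (E)-oxocarbenium triflate from 13 and the oxygen of 11, O-alkyl group (2R,3Z)-2-(Ar-methyl)-5-(trimethylsilyl)pent-3-en-1-yl | COc1cc(C[C@H](/C=C\C[Si](C)(C)C)C/[O+]=C/c2ccc(O[Si](C(C)C)(C(C)C)C(C)C)c(OC)c2)ccc1O[Si](C(C)C)(C(C)C)C(C)C.[O-]S(=O)(=O)C(F)(F)F | intermediate
15 | (2S,3R,4R)-3-ethenyl-2-[3-methoxy-4-(triisopropylsilyloxy)phenyl]-4-{[3-methoxy-4-(triisopropylsilyloxy)phenyl]methyl}oxolane | COc1cc(C[C@H]2CO[C@H](c3ccc(O[Si](C(C)C)(C(C)C)C(C)C)c(OC)c3)[C@@H]2C=C)ccc1O[Si](C(C)C)(C(C)C)C(C)C | intermediate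
16 | (2S,3R,4R)-2-[3-methoxy-4-(triisopropylsilyloxy)phenyl]-4-{[3-methoxy-4-(triisopropylsilyloxy)phenyl]methyl}oxolane-3-carbaldehyde | COc1cc(C[C@H]2CO[C@H](c3ccc(O[Si](C(C)C)(C(C)C)C(C)C)c(OC)c3)[C@@H]2C=O)ccc1O[Si](C(C)C)(C(C)C)C(C)C | intermediate
17 | [(2S,3S,4R)-2-[3-methoxy-4-(triisopropylsilyloxy)phenyl]-4-{[3-methoxy-4-(triisopropylsilyloxy)phenyl]methyl}oxolan-3-yl]methanol | COc1cc(C[C@H]2CO[C@H](c3ccc(O[Si](C(C)C)(C(C)C)C(C)C)c(OC)c3)[C@@H]2CO)ccc1O[Si](C(C)C)(C(C)C)C(C)C | intermediate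
18 | p-coumaric acid, (2E)-3-(4-hydroxyphenyl)prop-2-enoic acid | OC(=O)/C=C/c1ccc(O)cc1 | starting material
19 | [(2S,3S,4R)-2-[3-methoxy-4-(triisopropylsilyloxy)phenyl]-4-{[3-methoxy-4-(triisopropylsilyloxy)phenyl]methyl}oxolan-3-yl]methyl (2E)-3-(4-hydroxyphenyl)prop-2-enoate | COc1cc(C[C@H]2CO[C@H](c3ccc(O[Si](C(C)C)(C(C)C)C(C)C)c(OC)c3)[C@@H]2COC(=O)/C=C/c2ccc(O)cc2)ccc1O[Si](C(C)C)(C(C)C)C(C)C | intermediate
20 | [(2S,3S,4R)-2-(4-hydroxy-3-methoxyphenyl)-4-[(4-hydroxy-3-methoxyphenyl)methyl]oxolan-3-yl]methyl (2E)-3-(4-hydroxyphenyl)prop-2-enoate | COc1cc(C[C@H]2CO[C@H](c3ccc(O)c(OC)c3)[C@@H]2COC(=O)/C=C/c2ccc(O)cc2)ccc1O | target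

**Step count**

Total steps: 11. Longest linear sequence: 9 steps (1, 2, 3, 4, 6, 8, 9, 10, 11); steps 5 and 7 make the two side components.

**Steps most likely to fail**

Step 8. The oxocarbenium ion may form slowly or reversibly from the electron-rich aldehyde, so that protodesilylation of the allylsilane competes. The product may also ionise at the C2–O1 bond under the Lewis acid and lose the cis relationship. The fallback sets out from 11 (with 13) and comes back at 15; it pre-forms the C2–O1 bond so that ionisation is unimolecular and fast at −78 °C. Compound 11 is desilylated at oxygen (pyridinium p-toluenesulfonate, MeOH, 0 °C) to (2R,3Z)-2-(Ar-methyl)-5-(trimethylsilyl)pent-3-en-1-ol F1. Aldehyde 13 is oxidised (NaClO2, NaH2PO4, 2-methylbut-2-ene, t-BuOH/H2O) to 3-methoxy-4-(triisopropylsilyloxy)benzoic acid F2. Steglich coupling (dicyclohexylcarbodiimide, 4-dimethylaminopyridine, CH2Cl2) gives the benzoate ester F3. Reductive acetylation (i-Bu2AlH, CH2Cl2, −78 °C; then Ac2O, pyridine, 4-dimethylaminopyridine) gives the α-acetoxy ether F4. BF3·OEt2 (CH2Cl2, −78 °C, minutes) ionises F4 to the same oxocarbenium ion, which should close to 15.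

Step 3. Facial control in the enamine addition may be incomplete, and retro-aldol or hemiacetal oligomerisation of 4 during work-up may erode enantiopurity and yield. The fallback sets out from 3 and comes back at 5; it uses an Evans oxazolidinone. Pinnick oxidation of 3 (NaClO2, NaH2PO4, 2-methylbut-2-ene) gives 3-Ar-propanoic acid F5. Its mixed pivalic anhydride (t-BuCOCl, Et3N) acylates the N-lithio derivative (n-BuLi) of (4R)-4-benzyl-1,3-oxazolidin-2-one to give the imide F6. Hydroxymethylation of the titanium enolate (TiCl4, i-Pr2NEt, CH2Cl2, 0 °C; then 1,3,5-trioxane, TiCl4) places the electrophile anti to the benzyl group and should give the (2S)-hydroxymethyl imide F7. Silylation (Et3SiCl, imidazole) gives the silyl ether imide F8. LiBH4 (THF, MeOH, 0 °C) removes the auxiliary to give (2R)-2-(Ar-methyl)-3-(triethylsilyloxy)propan-1-ol F9. Dess–Martin periodinane with NaHCO3 oxidises F9 to 5.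

Step 6. Z-selectivity in oxaphosphetane formation may be incomplete, and the basic ylide may epimerise 5 or cause β-elimination. The fallback sets out from 5 and comes back at 11; it makes the alkene by alkyne semi-hydrogenation, which gives only the Z-isomer. Corey–Fuchs olefination of 5 (CBr4, PPh3, Et3N, CH2Cl2, 0 °C) gives the 1,1-dibromoalkene F10. Treatment with n-BuLi (2.1 equiv, THF, −78 °C) and trapping of the lithium acetylide with (trimethylsilyl)methyl trifluoromethanesulfonate gives the propargylsilane F11. Semi-hydrogenation (H2, Pd/CaCO3 poisoned with Pb(OAc)2, quinoline, EtOAc) gives 11.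

**Further compounds**

F1 | step 8 | (2R,3Z)-2-{[3-methoxy-4-(triisopropylsilyloxy)phenyl]methyl}-5-(trimethylsilyl)pent-3-en-1-ol | COc1cc(C[C@H](/C=C\C[Si](C)(C)C)CO)ccc1O[Si](C(C)C)(C(C)C)C(C)C
F2 | step 8 | 3-methoxy-4-(triisopropylsilyloxy)benzoic acid | COc1cc(C(=O)O)ccc1O[Si](C(C)C)(C(C)C)C(C)C
F3 | step 8 | (2R,3Z)-2-{[3-methoxy-4-(triisopropylsilyloxy)phenyl]methyl}-5-(trimethylsilyl)pent-3-en-1-yl 3-methoxy-4-(triisopropylsilyloxy)benzoate | COc1cc(C[C@H](/C=C\C[Si](C)(C)C)COC(=O)c2ccc(O[Si](C(C)C)(C(C)C)C(C)C)c(OC)c2)ccc1O[Si](C(C)C)(C(C)C)C(C)C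
F4 | step 8 | [3-methoxy-4-(triisopropylsilyloxy)phenyl]{[(2R,3Z)-2-{[3-methoxy-4-(triisopropylsilyloxy)phenyl]methyl}-5-(trimethylsilyl)pent-3-en-1-yl]oxy}methyl acetate (both configurations at the acetal carbon) | COc1cc(C[C@H](/C=C\C[Si](C)(C)C)COC(OC(C)=O)c2ccc(O[Si](C(C)C)(C(C)C)C(C)C)c(OC)c2)ccc1O[Si](C(C)C)(C(C)C)C(C)C
F5 | step 3 | 3-[3-methoxy-4-(triisopropylsilyloxy)phenyl]propanoic acid | OC(=O)CCc1ccc(O[Si](C(C)C)(C(C)C)C(C)C)c(OC)c1
F6 | step 3 | (4R)-4-benzyl-3-{3-[3-methoxy-4-(triisopropylsilyloxy)phenyl]propanoyl}-1,3-oxazolidin-2-one | COc1cc(CCC(=O)N2C(=O)OC[C@H]2Cc2ccccc2)ccc1O[Si](C(C)C)(C(C)C)C(C)C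
F7 | step 3 | (4R)-4-benzyl-3-[(2S)-3-hydroxy-2-{[3-methoxy-4-(triisopropylsilyloxy)phenyl]methyl}propanoyl]-1,3-oxazolidin-2-one | COc1cc(C[C@@H](CO)C(=O)N2C(=O)OC[C@H]2Cc2ccccc2)ccc1O[Si](C(C)C)(C(C)C)C(C)C
F8 | step 3 | (4R)-4-benzyl-3-[(2S)-2-{[3-methoxy-4-(triisopropylsilyloxy)phenyl]methyl}-3-(triethylsilyloxy)propanoyl]-1,3-oxazolidin-2-one | COc1cc(C[C@@H](CO[Si](CC)(CC)CC)C(=O)N2C(=O)OC[C@H]2Cc2ccccc2)ccc1O[Si](C(C)C)(C(C)C)C(C)C
F9 | step 3 | (2R)-2-{[3-methoxy-4-(triisopropylsilyloxy)phenyl]methyl}-3-(triethylsilyloxy)propan-1-ol | COc1cc(C[C@H](CO)CO[Si](CC)(CC)CC)ccc1O[Si](C(C)C)(C(C)C)C(C)C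
F10 | step 6 | {[(2R)-4,4-dibromo-2-{[3-methoxy-4-(triisopropylsilyloxy)phenyl]methyl}but-3-en-1-yl]oxy}triethylsilane | COc1cc(C[C@H](C=C(Br)Br)CO[Si](CC)(CC)CC)ccc1O[Si](C(C)C)(C(C)C)C(C)C
F11 | step 6 | triethyl{[(2R)-2-{[3-methoxy-4-(triisopropylsilyloxy)phenyl]methyl}-5-(trimethylsilyl)pent-3-yn-1-yl]oxy}silane | COc1cc(C[C@H](C#CC[Si](C)(C)C)CO[Si](CC)(CC)CC)ccc1O[Si](C(C)C)(C(C)C)C(C)C
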